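Remark on the chemistry: 2,4,6-trimethoxyphenylacetic acid (1) is assumed to be a catalogue compound; it already carries the aryl–CH2 bond of the lactone.

## Analysis of the target

The target is a flavonol: a 4H-chromen-4-one (benzo ring A fused to pyranone ring C) with a 4-methoxyphenyl ring B on C2, hydroxyls on C3, C5 and C7, and a 2-methylbut-3-en-2-yl (1,1-dimethylallyl) group on C8. It has no stereocentre and no stereogenic double bond, so every problem is one of constitution. Ring A carries three oxygens (O1, 5-O, 7-O) that must be told apart, and the ring-B ether must stay methyl while the other three oxygens end up free. The sensitive groups are the terminal vinyl group beside the 7-hydroxyl (acid can close a dihydrofuran; hydrogenolysis is excluded), the oxidisable flavonol enol, and the electron-rich ring A. The difficulty is the quaternary benzylic carbon on C8, wedged between C7–O and C8a–O1. Electrophilic prenylation delivers the linear isomer, and any ring-C closure of a precursor with two free ortho-hydroxyls can put the group at C6 or at C8. The strategy rests on the fact that this quaternary carbon and O1 sit on the adjacent ring atoms C8 and C8a. With those two ring atoms they make up C3, C3a, C7a and O1 of a benzofuran-2(3H)-one, whose carbonyl carbon is at the right oxidation level to become the vinyl CH. The quaternary carbon can then be made by two methylations at an acidic lactone position, and the lactone oxygen marks which phenol becomes O1.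

## Retrosynthetic reasoning

18 to 17. The two phenolic O–H bonds at C5 and C7 are traced back to methoxymethyl acetals. Acetals tolerate the hydride, ylide, Grignard, hydroxide and peroxide steps before them, and they leave under mild acid that does not protonate a monosubstituted alkene. Benzyl ethers would need hydrogenolysis, which would saturate the vinyl group; methyl ethers could not be distinguished from the ring-B methoxy group.

17 to 15 (through 16). O1–C2 and the C3–O bond are cut, which opens ring C to the 2'-hydroxychalcone 15. The forward step is an oxidative cyclisation with base and peroxide. In 15 the only free phenol is the one next to the quaternary carbon, so closure can only give the 8-substituted flavonol. Nucleophilic peroxide leaves the isolated vinyl group alone, which an electrophilic oxidant would not.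

15 to 13 and 14. The Cα=Cβ bond of the enone is cut in the aldol sense. The aryl methyl ketone 13 is the only enolisable partner and aldehyde 14 cannot enolise, so the condensation has one course.

13 to 12 to 11. The C–CH3 bond of the acetyl group is cut to aldehyde 11 and a methyl nucleophile, with carbinol 12 between them. Direct acetylation of the arene is not used because Lewis acids would strip the acetals and would not choose between the two free ring positions.

11 to 10. The bond from ring A to the future C4 is cut. The forward reaction is a formylation that is delivered through the metal phenoxide, so the carbon goes only to the position next to the free hydroxyl. The other ring CH lies between the two acetal oxygens and para to the hydroxyl and is not reached. That free hydroxyl is free only because it was the lactone oxygen.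

10 to 8 (through 9) to 7. The vinyl C=C bond is cut to the aldehyde carbon of 9, the open form of lactol 8, which comes from partial reduction of lactone 7. The lactone carbonyl carbon is thus the vinyl CH, and reduction plus methylenation releases the tertiary allyl group and the O1 phenol together.

7 to 4 and 5 (through 6). Both C–CH3 bonds of the quaternary carbon are cut. This is the central disconnection: the crowded carbon is assembled by two displacements at methyl from the lactone enolate of 4, not by bringing a tertiary group to a hindered ring position.

4 to 3 to 1 (through 2). The acetal O–C bonds are removed to give dihydroxy lactone 3, and the lactone C–O bond and three O–CH3 bonds lead back to acid 1. Acid 1 is symmetrical, so lactonisation onto either ortho oxygen gives the same 3, and desymmetrisation costs nothing. Attaching the acid side chain to the unsubstituted triphenol by hydroxyalkylation with a two-carbon oxo acid was also weighed for this stage. It was set aside because the hydroxybenzyl intermediate on so electron-rich a ring would ionise and alkylate a second ring.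

## Alternatives that were turned down

Alternative 1: ring A grown on a pyranone by a ketene–alkyne benzannulation.
- Disconnection: C5–C6, C7–C8 and C5–C4a are cut, so that ring A disappears and a 4-pyranone carrying ring B and the C3 oxygen remains.
- Forward key step: Wolff rearrangement of diazo ketone A2 gives ketene A4. Its carbonyl carbon (future C5) and its substituted carbon (future C8) add across siloxyalkyne A3. Four-electron ring opening and six-electron closure onto the pyranone CH then give A1 after tautomerisation.
- For: every ring-A substituent is placed by construction, the 5-hydroxyl and the 7-silyl ether emerge differentiated, the C3 oxygen is present from the start, and the route is convergent. On regiochemical certainty it is at least as strong as the chosen route.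
- Against: the ketene carbon of A4 carries a tertiary group, so the cycloaddition must create a quaternary ring carbon beside another quaternary carbon. The final closure has to use a double bond of a cross-conjugated pyranone, which is itself photoreactive under the conditions that form A4. The pyranone core of A2 needs a long separate synthesis.
- Comparison: the uncertain step comes last, on the most valuable intermediate. The chosen route puts its uncertain step early, on a cheap lactone, and the bonds formed there are made at unhindered methyl groups.

Alternative 2: ring C closed at C2=C3 by ylide acylation and ester olefination.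
- Disconnection: C3–C4 and C2=C3 are cut.
- Forward key step: acid chloride A6 acylates the alkoxy-substituted phosphorane A7 at carbon (C3–C4). The stabilised ylide carbon then olefinates the neighbouring 4-methoxybenzoate carbonyl (C2=C3) to give A5, with the C3 oxygen as a 2-(trimethylsilyl)ethyl ether.
- For: ring C is closed without an oxidant, no aurone pathway exists, and the C3 oxygen arrives protected at the right oxidation level. On ring C it is stronger than step 10 of the chosen route.
- Against: it does nothing for C8. A6 would have to be made from aldehyde 11 by oxidation, aroylation and chlorination, the last beside acid-labile acetals. The acyl chloride is electron-rich and flanked on both sides, the ester carbonyl lies next to the tertiary group, and a keto-stabilised ylide is a sluggish olefinating agent for esters. A further deprotection is needed.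
- Comparison: it is longer and still depends on the lactone chemistry for the quaternary carbon. The chosen route keeps ring C classical and spends its one uncertain step on the quaternary carbon.

Alternative 3: ring C closed at C3–C4 by a carbene-catalysed benzoin reaction.
- Disconnection: C3–C4 is cut.
- Forward key step: a thiazolium-derived carbene converts the aryl aldehyde of dialdehyde A9 into an acyl anion equivalent, which adds to the aliphatic aldehyde to give the trans-3-hydroxyflavanone A8. A8 has the constitution and relative configuration of intermediate 16 and would still need dehydrogenation.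
- For: it would start from aldehyde 11 and skip steps 7 and 8, it installs the C3 oxygen without peroxide, and it cannot give an aurone.
- Against: A9 requires O-alkylation of the hindered phenoxide of 11 at a secondary benzylic carbon, followed by release of an enolisable α-aryloxy aldehyde beside the acetals. The aryl aldehyde is flanked on both sides and electron-rich, hence the poorer acyl-anion donor, while the aliphatic aldehyde is the better one. The wrong polarity would give the 3-keto-4-hydroxy isomer. Two stereocentres are set only to be destroyed.
- Comparison: it matches the chosen route on avoiding the aurone problem, but the saving of two steps is lost in making A9, and the C8 problem is again left to the lactone chemistry.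

Key step: step 3

## Route

Step 1
Reactants: 1 2,4,6-trimethoxyphenylacetic acid
Product: 3 4,6-dihydroxy-1-benzofuran-2(3H)-one, via 2,4,6-trihydroxyphenylacetic acid 2 (not isolated)
Conditions: BBr3 (5 equiv), CH2Cl2, −78 °C to rt; H2O; then TsOH (cat.), toluene, reflux
Reagents that add atoms: none
Why: Aryl methyl ether cleavage with BBr3 frees all three phenols, and the ortho-hydroxyphenylacetic acid lactonises under acid with loss of water; because 2 is symmetrical, either ortho-hydroxyl gives the same lactone.

Step 2
Reactants: 3 4,6-dihydroxy-1-benzofuran-2(3H)-one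
Product: 4 4,6-bis(methoxymethoxy)-1-benzofuran-2(3H)-one
Conditions: MOMCl (2.6 equiv), iPr2NEt (3.5 equiv), CH2Cl2, 0 °C to rt
Reagents that add atoms: chloromethyl methyl ether, COCCl
Why: Phenol O-alkylation with an α-chloro ether and a hindered amine; the amine is too weak to generate the lactone enolate in quantity, so the fast reaction of the phenols with the oxocarbenium-like electrophile should dominate.

Step 3
Reactants: 4 4,6-bis(methoxymethoxy)-1-benzofuran-2(3H)-one; 5 iodomethane
Product: 7 4,6-bis(methoxymethoxy)-3,3-dimethyl-1-benzofuran-2(3H)-one, via 3-monomethyl lactone 6 (not isolated)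
Conditions: NaH (2.5 equiv), MeI (5 equiv), THF–DMF, 0 °C to rt, 4 added slowly
Reagents that add atoms: iodomethane (5), CI
Why: NaH removes the benzylic lactone α-proton of 4 to give an enolate that is an aromatic 2-oxidobenzofuran; its C3 displaces iodide from MeI to give 6, whose remaining α-proton is still benzylic and next to the aryl ester carbonyl, so a second deprotonation and methylation give 7 and both C–CH3 bonds of the quaternary carbon form in one flask. The closest known reaction type is the C,C-dialkylation of benzofuran-2(3H)-one and arylacetic ester enolates with alkyl iodides. No ring is closed; the lactone ring stays intact and serves to hold C3 next to the oxygen that will become O1. No stereocentre remains, since the racemic stereocentre of 6 is erased by the second methylation. The selectivity needed is carbon against oxygen alkylation and alkylation against acyl transfer from unreacted lactone to the enolate. The soft iodide and the regained lactone carbonyl favour carbon, and slow addition of 4 to NaH with excess MeI present keeps enolate and free lactone apart. Both bond formations are displacements at methyl, so the crowding between the 4-OMOM group and the lactone oxygen does not hinder them. The MOM ethers are inert to NaH and MeI.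

Step 4
Reactants: 7 4,6-bis(methoxymethoxy)-3,3-dimethyl-1-benzofuran-2(3H)-one
Product: 8 4,6-bis(methoxymethoxy)-3,3-dimethyl-2,3-dihydro-1-benzofuran-2-ol (racemic)
Conditions: iBu2AlH (1.2 equiv), CH2Cl2, −78 °C; aqueous potassium sodium tartrate
Reagents that add atoms: none
Why: Partial reduction of a lactone to the lactol; the tetrahedral aluminium alkoxide is stable at low temperature and the gem-dimethyl group favours the closed form, while the new hemiacetal stereocentre is racemic and is lost on ring opening in step 5.

Step 5
Reactants: 8 4,6-bis(methoxymethoxy)-3,3-dimethyl-2,3-dihydro-1-benzofuran-2-ol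
Product: 10 3,5-bis(methoxymethoxy)-2-(2-methylbut-3-en-2-yl)phenol, via ring-opened hydroxy aldehyde 9 (not isolated)
Conditions: Ph3PCH3Br (3.5 equiv), KOtBu (3.3 equiv), THF, 0 °C to rt
Reagents that add atoms: methyltriphenylphosphonium bromide, C[P+](c1ccccc1)(c1ccccc1)c1ccccc1.[Br-]
Why: Wittig methylenation of a lactol through its open phenoxide aldehyde; the aldehyde has no α-hydrogen, so excess ylide can only olefinate it, and the small methylene ylide tolerates the neopentyl position.

Step 6
Reactants: 10 3,5-bis(methoxymethoxy)-2-(2-methylbut-3-en-2-yl)phenol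
Product: 11 2-hydroxy-4,6-bis(methoxymethoxy)-3-(2-methylbut-3-en-2-yl)benzaldehyde
Conditions: MgCl2 (2 equiv), Et3N (4 equiv), (CH2O)n (6 equiv), MeCN, reflux
Reagents that add atoms: paraformaldehyde (as formaldehyde), C=O
Why: Casnati–Skattebøl ortho-formylation: the magnesium phenoxide binds formaldehyde and delivers it through a six-membered chelate to the only free ortho carbon, and hydride transfer to a second formaldehyde gives the aldehyde; the CH between the two acetal oxygens is not in reach of the chelate.

Step 7
Reactants: 11 2-hydroxy-4,6-bis(methoxymethoxy)-3-(2-methylbut-3-en-2-yl)benzaldehyde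
Product: 12 1-[2-hydroxy-4,6-bis(methoxymethoxy)-3-(2-methylbut-3-en-2-yl)phenyl]ethan-1-ol (racemic)
Conditions: MeMgBr (3 equiv), THF, −20 to 0 °C; cold sat. NH4Cl; used crude
Reagents that add atoms: methylmagnesium bromide, C[Mg]Br
Why: Grignard addition to the aldehyde after the first equivalent has deprotonated the phenol; the new carbinol stereocentre is racemic and is removed in step 8.

Step 8
Reactants: 12 1-[2-hydroxy-4,6-bis(methoxymethoxy)-3-(2-methylbut-3-en-2-yl)phenyl]ethan-1-ol
Product: 13 1-[2-hydroxy-4,6-bis(methoxymethoxy)-3-(2-methylbut-3-en-2-yl)phenyl]ethan-1-one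
Conditions: MnO2 (activated, excess), CH2Cl2, rt
Reagents that add atoms: none
Why: Heterogeneous MnO2 oxidation of a benzylic alcohol under near-neutral conditions; the phenol, the acetals and the isolated alkene are not attacked, and the product is stabilised by the hydrogen bond from the ortho-hydroxyl.

Step 9
Reactants: 13 1-[2-hydroxy-4,6-bis(methoxymethoxy)-3-(2-methylbut-3-en-2-yl)phenyl]ethan-1-one; 14 4-methoxybenzaldehyde
Product: 15 (2E)-1-[2-hydroxy-4,6-bis(methoxymethoxy)-3-(2-methylbut-3-en-2-yl)phenyl]-3-(4-methoxyphenyl)prop-2-en-1-one
Conditions: KOH (50% aq.), EtOH, rt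
Reagents that add atoms: 4-methoxybenzaldehyde (14), COc1ccc(C=O)cc1
Why: Claisen–Schmidt condensation between the only enolisable ketone and a non-enolisable aldehyde; the elimination is reversible at the aldol stage and gives the E enone.

Step 10
Reactants: 15 (2E)-1-[2-hydroxy-4,6-bis(methoxymethoxy)-3-(2-methylbut-3-en-2-yl)phenyl]-3-(4-methoxyphenyl)prop-2-en-1-one
Product: 17 3-hydroxy-5,7-bis(methoxymethoxy)-2-(4-methoxyphenyl)-8-(2-methylbut-3-en-2-yl)-4H-chromen-4-one, via trans-3-hydroxyflavanone 16 (not isolated)
Conditions: H2O2 (30% aq., 5 equiv), NaOH (2 M aq.), MeOH, 0 °C to rt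
Reagents that add atoms: hydrogen peroxide, OO
Why: Algar–Flynn–Oyamada reaction: the phenoxide adds to the enone in the six-membered mode, the enolate is hydroxylated by peroxide anti to the aryl group to give trans-16, and further oxidation removes both stereocentres; the only free phenol lies next to the quaternary carbon, so only the 8-substituted flavonol can form, and the isolated vinyl group is inert to nucleophilic peroxide.

Step 11
Reactants: 17 3-hydroxy-5,7-bis(methoxymethoxy)-2-(4-methoxyphenyl)-8-(2-methylbut-3-en-2-yl)-4H-chromen-4-one
Product: 18 3,5,7-trihydroxy-2-(4-methoxyphenyl)-8-(2-methylbut-3-en-2-yl)-4H-chromen-4-one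
Conditions: HCl (2 M, MeOH–H2O), THF, 40 °C
Reagents that add atoms: none
Why: Acid-catalysed acetal exchange with methanol removes both MOM groups, the 5-O-acetal being helped by the neighbouring carbonyl; protonating the monosubstituted alkene would need a secondary cation and should not compete under these mild conditions, and the aryl methyl ether is untouched.

## Compound list

1 | 2,4,6-trimethoxyphenylacetic acid | COc1cc(OC)c(CC(=O)O)c(OC)c1 | starting material
2 | 2,4,6-trihydroxyphenylacetic acid | Oc1cc(O)c(CC(=O)O)c(O)c1 | intermediate (not isolated)
3 | 4,6-dihydroxy-1-benzofuran-2(3H)-one | O=C1Cc2c(O)cc(O)cc2O1 | intermediate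
4 | 4,6-bis(methoxymethoxy)-1-benzofuran-2(3H)-one | COCOc1cc(OCOC)c2c(c1)OC(=O)C2 | intermediate
5 | iodomethane | CI | starting material
6 | 4,6-bis(methoxymethoxy)-3-methyl-1-benzofuran-2(3H)-one (racemic) | COCOc1cc(OCOC)c2c(c1)OC(=O)C2C | intermediate (not isolated)
7 | 4,6-bis(methoxymethoxy)-3,3-dimethyl-1-benzofuran-2(3H)-one | COCOc1cc(OCOC)c2c(c1)OC(=O)C2(C)C | intermediate
8 | 4,6-bis(methoxymethoxy)-3,3-dimethyl-2,3-dihydro-1-benzofuran-2-ol (racemic) | COCOc1cc(OCOC)c2c(c1)OC(O)C2(C)C | intermediate
9 | 2-[2-hydroxy-4,6-bis(methoxymethoxy)phenyl]-2-methylpropanal | COCOc1cc(O)c(C(C)(C)C=O)c(OCOC)c1 | intermediate (not isolated)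
10 | 3,5-bis(methoxymethoxy)-2-(2-methylbut-3-en-2-yl)phenol | COCOc1cc(O)c(C(C)(C)C=C)c(OCOC)c1 | intermediate
11 | 2-hydroxy-4,6-bis(methoxymethoxy)-3-(2-methylbut-3-en-2-yl)benzaldehyde | C=CC(C)(C)c1c(O)c(C=O)c(OCOC)cc1OCOC | intermediate
12 | 1-[2-hydroxy-4,6-bis(methoxymethoxy)-3-(2-methylbut-3-en-2-yl)phenyl]ethan-1-ol (racemic) | C=CC(C)(C)c1c(O)c(C(C)O)c(OCOC)cc1OCOC | intermediate
13 | 1-[2-hydroxy-4,6-bis(methoxymethoxy)-3-(2-methylbut-3-en-2-yl)phenyl]ethan-1-one | C=CC(C)(C)c1c(O)c(C(C)=O)c(OCOC)cc1OCOC | intermediate
14 | 4-methoxybenzaldehyde | COc1ccc(C=O)cc1 | starting material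
15 | (2E)-1-[2-hydroxy-4,6-bis(methoxymethoxy)-3-(2-methylbut-3-en-2-yl)phenyl]-3-(4-methoxyphenyl)prop-2-en-1-one | C=CC(C)(C)c1c(O)c(C(=O)/C=C/c2ccc(OC)cc2)c(OCOC)cc1OCOC | intermediate
16 | trans-3-hydroxy-5,7-bis(methoxymethoxy)-2-(4-methoxyphenyl)-8-(2-methylbut-3-en-2-yl)-2,3-dihydro-4H-chromen-4-one (racemic; 2R,3R enantiomer drawn) | O[C@@H]1[C@@H](c2ccc(OC)cc2)Oc2c(C(C)(C)C=C)c(OCOC)cc(OCOC)c2C1=O | intermediate (not isolated)
17 | 3-hydroxy-5,7-bis(methoxymethoxy)-2-(4-methoxyphenyl)-8-(2-methylbut-3-en-2-yl)-4H-chromen-4-one | C=CC(C)(C)c1c(OCOC)cc(OCOC)c2c(=O)c(O)c(-c3ccc(OC)cc3)oc12 | intermediate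
18 | 3,5,7-trihydroxy-2-(4-methoxyphenyl)-8-(2-methylbut-3-en-2-yl)-4H-chromen-4-one | C=CC(C)(C)c1c(O)cc(O)c2c(=O)c(O)c(-c3ccc(OC)cc3)oc12 | target

## Step count and least certain steps

Total step count: 11. Longest linear sequence: 11 steps (1 to 18); 5 and 14 enter as purchased reagents.

Step 3 (key step). The most likely failure is acyl transfer between the lactone enolate and unreacted aryl lactone (self-condensation), followed by ring opening; methylation at the enolate oxygen or an incomplete second methylation are the lesser risks. The fallback builds the quaternary carbon on an open-chain ester and closes the lactone afterwards. It sets out from 1 and comes back at 7.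
- Esterification of 1 (MeOH, H2SO4) gives methyl (2,4,6-trimethoxyphenyl)acetate F1.
- Two rounds of LiN(iPr)2 and MeI in THF at −78 °C give methyl 2-methyl-2-(2,4,6-trimethoxyphenyl)propanoate F2.
- BBr3 cleaves the three aryl ethers, and the freed ortho-phenol closes onto the ester to give 4,6-dihydroxy-3,3-dimethyl-1-benzofuran-2(3H)-one F3, which has no enolisable hydrogen.
- MOMCl with iPr2NEt then gives 7.

Step 7 (with step 8). Carbinol 12 is an ortho-hydroxybenzyl alcohol on a very electron-rich ring. Loss of water through an ortho-quinone methide, during work-up or on the MnO2 surface, can lead to oligomerisation. The fallback masks the phenol so that this pathway is closed. It sets out from 11 and comes back at 13.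
- Allyl bromide and K2CO3 in DMF give 4,6-bis(methoxymethoxy)-3-(2-methylbut-3-en-2-yl)-2-(prop-2-en-1-yloxy)benzaldehyde F4.
- MeMgBr gives 1-[4,6-bis(methoxymethoxy)-3-(2-methylbut-3-en-2-yl)-2-(prop-2-en-1-yloxy)phenyl]ethan-1-ol F5.
- Dess–Martin periodinane buffered with NaHCO3 gives 1-[4,6-bis(methoxymethoxy)-3-(2-methylbut-3-en-2-yl)-2-(prop-2-en-1-yloxy)phenyl]ethan-1-one F6.
- Zerovalent palladium, as Pd(PPh3)4, with morpholine removes the O-allyl group and returns 13.

Step 10. The 6'-alkoxy group twists the enone and the tertiary group crowds the phenoxide. Both slow the six-membered conjugate addition, so epoxidation followed by five-membered closure (the aurone pathway) may take over. The fallback separates ring closure from C3 oxidation. It sets out from 15 and comes back at 17.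
- NaOAc in refluxing EtOH isomerises 15 to 5,7-bis(methoxymethoxy)-2-(4-methoxyphenyl)-8-(2-methylbut-3-en-2-yl)-2,3-dihydro-4H-chromen-4-one F7.
- DDQ in refluxing dioxane dehydrogenates it to 5,7-bis(methoxymethoxy)-2-(4-methoxyphenyl)-8-(2-methylbut-3-en-2-yl)-4H-chromen-4-one F8.
- Lithiation at C3 with LiN(iPr)2 at −78 °C, trapping with B(OMe)3 and oxidation of the boronate with H2O2/AcOH give 17; none of these reagents touches the vinyl group.

Step 11. If the 7-O-acetal needs forcing, the freed 7-hydroxyl may add across the neighbouring vinyl group under acid and close a dihydrofuran ring. The fallback removes the acetals without a Brønsted acid. It sets out from 17 and ends at 18.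
- Et3SiOTf with 2,2'-bipyridyl in CH2Cl2 at 0 °C exchanges the aryl acetals for silyl ethers and silylates the 3-hydroxyl. This should give 2-(4-methoxyphenyl)-8-(2-methylbut-3-en-2-yl)-3,5,7-tris[(triethylsilyl)oxy]-4H-chromen-4-one F9.
- Bu4NF buffered with AcOH in THF at 0 °C then releases 18.

## Further compounds

F1 | step 3 | methyl (2,4,6-trimethoxyphenyl)acetate | COC(=O)Cc1c(OC)cc(OC)cc1OC
F2 | step 3 | methyl 2-methyl-2-(2,4,6-trimethoxyphenyl)propanoate | COC(=O)C(C)(C)c1c(OC)cc(OC)cc1OC
F3 | step 3 | 4,6-dihydroxy-3,3-dimethyl-1-benzofuran-2(3H)-one | CC1(C)C(=O)Oc2cc(O)cc(O)c21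
F4 | step 7 | 4,6-bis(methoxymethoxy)-3-(2-methylbut-3-en-2-yl)-2-(prop-2-en-1-yloxy)benzaldehyde | C=CCOc1c(C=O)c(OCOC)cc(OCOC)c1C(C)(C)C=C
F5 | step 7 | 1-[4,6-bis(methoxymethoxy)-3-(2-methylbut-3-en-2-yl)-2-(prop-2-en-1-yloxy)phenyl]ethan-1-ol (racemic) | C=CCOc1c(C(C)O)c(OCOC)cc(OCOC)c1C(C)(C)C=C
F6 | step 7 | 1-[4,6-bis(methoxymethoxy)-3-(2-methylbut-3-en-2-yl)-2-(prop-2-en-1-yloxy)phenyl]ethan-1-one | C=CCOc1c(C(C)=O)c(OCOC)cc(OCOC)c1C(C)(C)C=C
F7 | step 10 | 5,7-bis(methoxymethoxy)-2-(4-methoxyphenyl)-8-(2-methylbut-3-en-2-yl)-2,3-dihydro-4H-chromen-4-one (racemic) | C=CC(C)(C)c1c(OCOC)cc(OCOC)c2c1OC(c1ccc(OC)cc1)CC2=O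
F8 | step 10 | 5,7-bis(methoxymethoxy)-2-(4-methoxyphenyl)-8-(2-methylbut-3-en-2-yl)-4H-chromen-4-one | C=CC(C)(C)c1c(OCOC)cc(OCOC)c2c(=O)cc(-c3ccc(OC)cc3)oc12
F9 | step 11 | 2-(4-methoxyphenyl)-8-(2-methylbut-3-en-2-yl)-3,5,7-tris[(triethylsilyl)oxy]-4H-chromen-4-one | C=CC(C)(C)c1c(O[Si](CC)(CC)CC)cc(O[Si](CC)(CC)CC)c2c(=O)c(O[Si](CC)(CC)CC)c(-c3ccc(OC)cc3)oc12
A1 | alternative 1 | 5-hydroxy-3-(methoxymethoxy)-2-(4-methoxyphenyl)-8-(2-methylbut-3-en-2-yl)-7-{[tri(propan-2-yl)silyl]oxy}-4H-chromen-4-one | C=CC(C)(C)c1c(O[Si](C(C)C)(C(C)C)C(C)C)cc(O)c2c(=O)c(OCOC)c(-c3ccc(OC)cc3)oc12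
A2 | alternative 1 | 6-(1-diazo-3,3-dimethyl-2-oxopent-4-en-1-yl)-3-(methoxymethoxy)-2-(4-methoxyphenyl)-4H-pyran-4-one | C=CC(C)(C)C(=O)C(=[N+]=[N-])c1cc(=O)c(OCOC)c(-c2ccc(OC)cc2)o1
A3 | alternative 1 | (ethynyloxy)tri(propan-2-yl)silane | C#CO[Si](C(C)C)(C(C)C)C(C)C
A4 | alternative 1 | 2-[5-(methoxymethoxy)-6-(4-methoxyphenyl)-4-oxo-4H-pyran-2-yl]-3,3-dimethylpenta-1,4-dien-1-one | C=CC(C)(C)C(=C=O)c1cc(=O)c(OCOC)c(-c2ccc(OC)cc2)o1
A5 | alternative 2 | 5,7-bis(methoxymethoxy)-2-(4-methoxyphenyl)-8-(2-methylbut-3-en-2-yl)-3-[2-(trimethylsilyl)ethoxy]-4H-chromen-4-one | C=CC(C)(C)c1c(OCOC)cc(OCOC)c2c(=O)c(OCC[Si](C)(C)C)c(-c3ccc(OC)cc3)oc12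
A6 | alternative 2 | 2-(chlorocarbonyl)-3,5-bis(methoxymethoxy)-6-(2-methylbut-3-en-2-yl)phenyl 4-methoxybenzoate | C=CC(C)(C)c1c(OCOC)cc(OCOC)c(C(=O)Cl)c1OC(=O)c1ccc(OC)cc1
A7 | alternative 2 | triphenyl{[2-(trimethylsilyl)ethoxy]methylidene}phosphorane | C[Si](C)(C)CCOC=P(c1ccccc1)(c1ccccc1)c1ccccc1
A8 | alternative 3 | (2R,3R)-3-hydroxy-5,7-bis(methoxymethoxy)-2-(4-methoxyphenyl)-8-(2-methylbut-3-en-2-yl)-2,3-dihydro-4H-chromen-4-one (trans; one enantiomer of the racemate) | O[C@@H]1[C@@H](c2ccc(OC)cc2)Oc2c(C(C)(C)C=C)c(OCOC)cc(OCOC)c2C1=O
A9 | alternative 3 | 2-[2-formyl-3,5-bis(methoxymethoxy)-6-(2-methylbut-3-en-2-yl)phenoxy]-2-(4-methoxyphenyl)acetaldehyde (racemic) | C=CC(C)(C)c1c(OCOC)cc(OCOC)c(C=O)c1OC(C=O)c1ccc(OC)cc1
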